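## Structural features

The target is a cis-fused decalin of the eremophilane type. Ring B (C10, C1, C2, C3, C4, C5) is a cyclohexanone whose C2 carbonyl lies between the C1 and C3 methylenes. Ring A (C5 to C10) carries the isopropenyl group at C7, the acetate at C8 and the tiglate at C9, and the rings share the C5–C10 bond. Six contiguous stereocentres run around the periphery (C4, C5, C10, C9, C8, C7; 4S,5R,7R,8R,9S,10S in this numbering). The C4 and C5 methyls are cis, the C10 hydrogen is cis to the C5 methyl, and the C8 and C9 oxygens are cis to each other and to C4 on one face of ring A (called β below), opposite the C7 side chain, the C5 methyl and the C10 hydrogen (α). In the preferred chair–chair conformer the C7 and C8 substituents are equatorial while the C9 ester is axial and 1,3-diaxial to the C5–C4 bond, so the C9 oxygen is hindered. The fragile groups are two different esters on a cis-diol (acyl migration under base), the conjugated tiglate, and the isopropenyl group (acid-induced isomerisation to the isopropylidene position, and reactive toward any borane). The real difficulty is the quaternary C5 flanked by the C4 and C10 stereocentres, together with a differentiated, hindered cis-diol next to the C7 side chain. The key step exploits the C2 carbonyl between two methylenes whose outer neighbours C10 and C4 both carry hydrogen: this is the pattern left when a C10=C1 and a C4=C3 double bond (a 1,4-diene spanning C5) are hydroborated by one boron atom and boron is then exchanged for a carbonyl carbon, closing ring B.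

## Logic of the disconnections

**25 to 24.** The C11=C12 double bond is cut back to a C11–O bond. A free isopropenyl group cannot be present while boron is in the molecule, and the C11 oxygen comes with the starting material. The gain is that a third alkene never competes in the key step. The demand is an elimination toward a methyl group and not toward C7.

**24 to 23, 22, and 20 + 21.** The ester C–O bonds are cut in the order acetate (24 to 23), then the ketal joining O8 and O11 (23 to 22), then the tiglate (22 to 20 + 21). The hindered axial C9 ester is thus made first, while no other acyl group or free hydroxyl is present, and the easy equatorial C8 acetate last. The gain is that the two esters are differentiated by design and neither is exposed to an alkoxide on the neighbouring carbon. The demand is a forcing acylation of the C9 hydroxyl.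

**20 to 19.** The O9–Si bond is cut. The silyl group only protects O9 from B–H and adds bulk on the β face; its removal must leave the ketal intact.

**19 to 15 + 16.** The C1–C2 and C2–C3 bonds are cut, so ring B is opened to a 1,4-diene and a one-carbon unit. This removes ring B, the C2 carbonyl and the C4 and C10 stereocentres in one operation and leaves a monocyclic ring A that already holds C5, C7, C8 and C9. The demands are hydrogen delivery to C10 from the α face, a ring closure that puts the C4 methyl cis to the C5 methyl, and attack on the methylene before the isopropenyl group.

**15 to 14 to 13.** The O9–Si bond and then the C9–H bond are cut, leading to a C9 ketone conjugated with the exocyclic methylene. The demand is 1,2-reduction from the α face so that O9 ends axial and cis to O8.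

**13 to 9.** The C10=C1 bond is cut, leaving a C9 enol derivative with defined regiochemistry. The methylene carbon is then added at the only enolate carbon that the previous step creates. The demand is a small electrophile that reacts next to the quaternary C5.

**9 to 7 + 8.** The C5–C4 bond is cut. Conjugate addition to the β-methyl enone builds the quaternary centre and delivers the enol derivative needed above. The demand is addition trans to the C7 side chain.

**7 to 6 to 4 to 3.** The ketal C–O bonds and then the C8–O bond are cut. The C8 oxygen is introduced at the only kinetically enolisable position of the enone, anti to the C7 side chain, and tied at once to O11. The gains are one protecting group for two hydroxyls and a locked ring A chair. The demand is α′- and not γ-enolisation.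

**3 to 2 to 1.** The C11–O bond is traced to the external cyclopropane bond of 2, and the C9 carbonyl to an allylic methylene of 1. The terpene 1 supplies C7 in the right absolute configuration, C11 with both methyls, and the C5 methyl. The demand is capture of the tertiary cation by water before proton loss.

## Other disconnections considered

**Alternative 1:** The cut is a retro-[3,3] shift: the C4–C5 bond is opened and C2 is reconnected to C7. This turns the cis-decalenone A1 into the bridged bicyclo[2.2.2]octenol A2, which carries a (Z)-propenyl group on the carbinol carbon.
- Forward step: the potassium alkoxide of A2 (KH, 18-crown-6) would undergo an anionic oxy-Cope rearrangement through the boat geometry enforced by the bicycle. It forms C4–C5, releases ring A as a C6=C7 cyclohexene and delivers the C2 carbonyl as its enolate.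
- In its favour: C4, C5 and C10 are set in one concerted, suprafacial event, so the cis ring fusion and the cis methyls follow from geometry alone. On stereochemical certainty this alternative is better than the chosen plan, whose two new centres depend on two separate face selections. It is the equal of the chosen plan in giving the C2 ketone directly.
- Against it here: A1 has an oxygen at C1 (the ketal) that the target lacks. Ring A arrives with no C7 side chain and no C9 oxygen, and its C8 benzyloxy group is on the α face, opposite to the C8 acetate of the target. The isopropenyl group, the C9 oxygen and a corrected C8 centre would all have to be added to a ring that offers only an alkene and one ether as handles. The bridged carbinol is most naturally reached by a cycloaddition that gives racemic material.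
- Comparison: on structure, the chosen plan has all three ring A substituents in place before ring B is closed. On mechanism, the sigmatropic step is the more predictable. On step economy, the short access to A2 would probably be outweighed by the C1 deoxygenation and the work on ring A, and the absolute configuration would need a resolution or an asymmetric cycloaddition, where the chosen plan takes it from the chiral pool.

**Alternative 2:** The cut removes C3–C4 and C5–C10 at once, opening both rings of the cycloadduct A3 to the acyclic trienone A4.
- Forward step: an intramolecular Diels–Alder reaction of the 2-silyloxydiene (C10=C1–C2=C3) of A4 with its (E)-tiglyl ketone (C4=C5), joined through C6–C9.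
- In its favour: it is the most convergent of the four plans. Two rings, two C–C bonds and the C4, C5 and C10 centres arise in one step. The (E)-alkene fixes the cis methyls as reliably as the boracycle does (an equal point). The C2 carbonyl is latent in the silyl enol ether, and the C7 isopropenyl group and both ring A oxygens are already present with the correct configurations. In functional-group readiness after the key step it is better than the chosen plan.
- Against it here: A3 has a C6 ketone that the target lacks. It would have to be removed from a position flanked by the quaternary C5 and an epimerisable C7 bearing a β,γ-unsaturated isopropenyl group, in the presence of the C2 carbonyl. The cis fusion requires one particular endo/exo mode and π-face, which the tether does not obviously enforce. The trisubstituted dienophile may need Lewis acid activation that threatens the acetonide and the silyloxydiene. A4, with three contiguous stereocentres and a deconjugated α-isopropenyl ketone, is itself demanding to assemble. The cis-diol freed from the acetonide must be differentiated late, with the risk of acyl migration.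
- Comparison: on structure the cycloadduct is closer to the target except at C6. On mechanism the chosen step has the better-defined stereochemical model. On step economy the gain in ring construction would probably be spent on the C6 deoxygenation and the diol differentiation.

**Alternative 3:** The cut removes C5–C6 and C7–C8, so ring A is taken off a preformed ring B: the annulation product A5 goes back to the methylenecyclohexane aldehyde A6 and but-3-en-2-one A7.
- Forward step: hydrogen-atom transfer from an iron hydride (Fe(acac)3, PhSiH3) to the exocyclic methylene of A6 gives the tertiary C5 radical and creates the C5 methyl. The radical adds to A7 (C5–C6), and after reduction the enolate closes onto the C8 aldehyde (C7–C8).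
- In its favour: the quaternary centre and ring A form under mild, neutral conditions. C4 and C10 are settled on a simple cyclohexane beforehand. The C7 acetyl group is a regiochemically unambiguous precursor of the isopropenyl group by methylenation, which is better than the tertiary alcohol dehydration of the chosen plan. C8 and C9 arrive oxygenated and already differentiated, an equal point.
- Against it here: three centres (C5, C7, C8) are set in a radical addition and an aldol closure whose facial preferences are not secured by any rigid element. A5, with its C9 ether trans to the C8 hydroxyl, is epimeric with the target at C9. Either the aldehyde must carry the opposite C9 configuration, leading to A8, or C9 must be inverted later at a hindered position. The β-hydroxy ketone of A5 is prone to retro-aldol cleavage, dehydration and C7 epimerisation under basic methylenation conditions. A6 needs its own multistep synthesis with three stereocentres.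
- Comparison: on structure both plans build the decalin one ring at a time, in opposite order. On mechanism the boracycle gives a clearer stereochemical rationale than the radical–polar sequence. On step economy the two are probably comparable.

Key step: step 10

Assumption: the C8 oxygen and the protecting groups on 15 and 19 are treated as spectator groups on the unchanged carbon skeletons of the ring A 1,4-diene and the cis-decalin-2-one. Commercial (+)-3-carene is taken to be the (1S,6R) enantiomer of high optical purity.

Remark: three features distinguish this route from an entry by catalytic asymmetric isopropenyl addition to cyclohex-2-en-1-one with the C8 oxygen added after ring B.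
- The C7 centre, the masked side chain and the β-methyl enone come from one terpene. This avoids the regiochemically ambiguous dehydrogenation of a 3-substituted cyclohexanone and a radical hydration of an isopropenyl group next to an enone.
- O8 is introduced where C8 is the only enolisable position.
- C9 is reduced once and never re-oxidised. No C9 ketone with an epimerisable C10, no C2 ketal and no acetate next to a free hydroxyl appear after the key step.

Step 1
Reactants: 1 (+)-3-carene [(1S,6R)-3,7,7-trimethylbicyclo[4.1.0]hept-3-ene]
Product: 2 (1R,6S)-4,7,7-trimethylbicyclo[4.1.0]hept-3-en-2-one (car-3-en-5-one)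
Conditions: t-BuOOH (70% aq.), Cr(CO)6 (cat.), MeCN, reflux
Reagents that add atoms: tert-butyl hydroperoxide, CC(C)(C)OO
Why: Chromium-catalysed allylic oxidation with a hydroperoxide; hydrogen abstraction at the ring methylene next to the unsubstituted alkene carbon gives the allyl radical with a tertiary terminus, and oxygenation at its secondary end should give the enone conjugated with the trisubstituted alkene and the cyclopropane; no stereocentre is touched.

Step 2
Reactants: 2 car-3-en-5-one
Product: 3 (S)-5-(2-hydroxypropan-2-yl)-3-methylcyclohex-2-en-1-one
Conditions: H2SO4 (50% aq.), 0 °C; NaHCO3 work-up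
Reagents that add atoms: water, O
Why: Acid-catalysed homoconjugate (1,5-) addition of water to a cyclopropyl ketone: the protonated enone opens the external cyclopropane bond, which overlaps best with the carbonyl π system and leaves a tertiary cation, and water captures it; the cyclopropane CH that becomes C7 is not involved, so its configuration is carried over from 1.

Step 3
Reactants: 3 (S)-5-(2-hydroxypropan-2-yl)-3-methylcyclohex-2-en-1-one
Product: 4 bis(trimethylsilyl) dienol ether of 3 (C9–OSiMe3 with C8=C9 and C10=C5 double bonds; C11–OSiMe3)
Conditions: LiN(i-Pr)2 (2.3 equiv), Me3SiCl, THF, −78 → 0 °C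
Reagents that add atoms: chlorotrimethylsilane, C[Si](C)(C)Cl
Why: Kinetic α′-deprotonation of an enone at C8 gives the cross-conjugated dienolate, which is silylated on oxygen together with the tertiary alkoxide; this defines the regiochemistry of the oxidation that follows.

Step 4
Reactants: 4 bis(trimethylsilyl) dienol ether
Product: 6 (5S,6R)-6-hydroxy-5-(2-hydroxypropan-2-yl)-3-methylcyclohex-2-en-1-one (C8 hydroxyl trans to the C7 side chain), via silyloxy ketone 5 (not isolated)
Conditions: mCPBA, NaHCO3, CH2Cl2, −20 °C; then HCl (1 M), THF, 0 °C
Reagents that add atoms: 3-chloroperbenzoic acid, OOC(=O)c1cccc(Cl)c1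
Why: Rubottom oxidation: the peracid epoxidises the electron-rich enol ether double bond (not the electron-poor enone alkene) on the face away from the bulky C7 side chain, silyl migration gives 5, and dilute acid removes both silyl groups; the trans-diequatorial C7/C8 arrangement is also the thermodynamic one, so enolisation cannot erode it.

Step 5
Reactants: 6 (5S,6R)-6-hydroxy-5-(2-hydroxypropan-2-yl)-3-methylcyclohex-2-en-1-one
Product: 7 trans-fused acetonide of 6 (2,2,4,4,6-pentamethyl-4a,5-dihydro-4H-1,3-benzodioxin-8(8aH)-one; O8 and O11 bridged by CMe2)
Conditions: Me2C(OMe)2, pyridinium p-toluenesulfonate (cat.), CH2Cl2, 20 °C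
Reagents that add atoms: 2,2-dimethoxypropane, COC(C)(C)OC
Why: Acid-catalysed transketalisation closes a 1,3-dioxane across the diequatorial C8–O and C7–C11 bonds; one group protects both hydroxyls, masks the C7 side chain and locks the ring A chair.

Step 6
Reactants: 7 trans-fused acetonide enone; 8 isopropenylmagnesium bromide
Product: 9 trimethylsilyl enol ether of the conjugate adduct (C9–OSiMe3 with C9=C10; C5 bearing β-isopropenyl and α-methyl)
Conditions: CuBr·SMe2 (20 mol %), Me3SiCl, DMPU, THF, −78 → −40 °C; Et3N, pentane work-up
Reagents that add atoms: chlorotrimethylsilane, C[Si](C)(C)Cl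
Why: Copper-catalysed conjugate addition of a Grignard reagent with silyl chloride trapping; the nucleophile adds to C5 axially on the face opposite the equatorial C7 substituent (the usual trans outcome for 5-substituted cyclohexenones), which sets the quaternary centre with isopropenyl β and axial, and the enolate is fixed as the C9=C10 enol ether.

Step 7
Reactants: 9 trimethylsilyl enol ether
Product: 13 α-methylene ketone (C9 ketone with exocyclic C10=C1H2), via lithium enolate 10 (not isolated), via Mannich base 11 (not isolated), via methiodide 12 (not isolated)
Conditions: MeLi, THF, 0 °C; CH2=NMe2+ I−, −78 → 20 °C; MeI, CH2Cl2; NaHCO3 (aq.)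
Reagents that add atoms: N,N-dimethylmethyleneiminium iodide (Eschenmoser's salt), C=[N+](C)C.[I-]
Why: Mannich reaction of a regiodefined lithium enolate with a small, highly reactive iminium ion that tolerates the neighbouring quaternary C5, then quaternisation and E1cB loss of trimethylamine; C10 becomes trigonal, so its transient configuration is irrelevant, and releasing the enolate with MeLi avoids free iodotrimethylsilane near the acetonide.

Step 8
Reactants: 13 α-methylene ketone
Product: 14 allylic alcohol (C9 hydroxyl β and axial, cis to O8)
Conditions: NaBH4, CeCl3·7H2O, MeOH, −78 °C
Reagents that add atoms: none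
Why: Luche reduction gives 1,2-addition to the enone; attack from the β face is blocked by the axial C5 isopropenyl group 1,3 to the carbonyl in the locked chair, so hydride should enter from the α face and leave the hydroxyl axial and β.

Step 9
Reactants: 14 allylic alcohol
Product: 15 C9 triethylsilyl ether (ring A 1,4-diene: exocyclic C10=C1H2 and C5 isopropenyl; O8/O11 acetonide)
Conditions: Et3SiOTf, 2,6-lutidine, CH2Cl2, −78 → 0 °C
Reagents that add atoms: triethylsilyl trifluoromethanesulfonate, CC[Si](CC)(CC)OS(=O)(=O)C(F)(F)F
Why: Silylation of a hindered secondary alcohol with a silyl triflate; the ether keeps the hydroxyl from consuming B–H and adds bulk on the β face of the methylene.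

Step 10
Reactants: 15 C9 triethylsilyl ether diene; 16 carbon monoxide
Product: 19 8β,11-(isopropylidenedioxy)-9β-(triethylsilyloxy)-cis-eremophilan-2-one (C4 methyl cis to C5 methyl; C10 hydrogen cis to C5 methyl), via B-thexyl borinane 17 (not isolated), via hydroxyborinic acid 18 (not isolated)
Conditions: ThxBH2 (from BH3·THF and 2,3-dimethylbut-2-ene), THF, −20 → 25 °C; CO (70 bar), H2O, 50 °C; NaOAc, H2O2 (30%), 50 °C
Reagents that add atoms: none
Why: Thexylborane adds across the exocyclic C10=C1 bond in the usual four-centre, anti-Markovnikov syn fashion (boron on C1, hydrogen on C10), and the remaining B–H bond then adds intramolecularly to the C5 isopropenyl group (boron on C3, hydrogen on C4) to give the B-thexyl borinane 17. Carbon monoxide binds to boron, the C1 and C3 alkyl groups migrate in turn from boron to the carbonyl carbon while water arrests the sequence at 18 before the thexyl group can move, and buffered peroxide cleaves the last C–B bond to release the C2 ketone. The closest known reaction type is the cyclic hydroboration of 1,4-dienes with thexylborane followed by carbonylation to cyclohexanones. Ring B is closed as a six-membered boracycle by a 6-endo intramolecular hydroboration and is then turned into the carbocycle by two 1,2-shifts (expansion to a seven-membered acylborane, then contraction with C2 in the place of boron). C10 is set in the first, intermolecular addition: in the chair locked by the trans-fused acetonide the C5 isopropenyl and C9 silyloxy groups are both axial on the β face (the arrangement that also minimises allylic strain with the methylene), so hydrogen reaches C10 from the α face and C1 ends equatorial, cis to C4. C4 is set in the ring-closing addition through a chair-like boracyclic transition state in which the transferred hydrogen bridges boron and C4 axially and the thexyl group and the C4 methyl are equatorial, the alternative placing that methyl 1,3-diaxial to C9; this puts the C4 methyl cis to the C5 methyl. The step needs chemoselectivity (no third alkene, secured by the acetonide that masks the C7 side chain), the right order of attack (methylene first, since a borane attached first to the neopentyl-type isopropenyl group could reach C10=C1 only through a strained boat), and inertness of the silyl ether and the acetal to B–H and to the buffered oxidation.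

Step 11
Reactants: 19 key-step ketone
Product: 20 9β-hydroxy-8β,11-(isopropylidenedioxy)-cis-eremophilan-2-one
Conditions: Bu4NF, THF, 0 → 20 °C
Reagents that add atoms: none
Why: Fluoride cleavage of the silyl ether; the acetonide is untouched, and the C2 ketone has only methylene α-positions, so no stereocentre can epimerise.

Step 12
Reactants: 20 C9 alcohol; 21 tigloyl chloride [(E)-2-methylbut-2-enoyl chloride]
Product: 22 8β,11-(isopropylidenedioxy)-2-oxo-cis-eremophilan-9β-yl tiglate
Conditions: DMAP, pyridine, toluene, 60 °C
Reagents that add atoms: none
Why: DMAP-catalysed acylation through the acylpyridinium ion at the only free hydroxyl; the forcing conditions needed for the axial C9 oxygen are harmless because no other ester is present yet, and pyridine as the only base limits γ-deprotonation of the acid chloride.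

Step 13
Reactants: 22 tiglate acetonide
Product: 23 8β,11-dihydroxy-2-oxo-cis-eremophilan-9β-yl tiglate
Conditions: AcOH/H2O (4:1), 40 °C
Reagents that add atoms: none
Why: Mild acid hydrolysis of the strained 2,2,4,4-tetrasubstituted 1,3-dioxane; dilute acid neither dehydrates the tertiary alcohol nor promotes migration of the hindered conjugated ester.

Step 14
Reactants: 23 diol tiglate
Product: 24 8β-acetoxy-11-hydroxy-2-oxo-cis-eremophilan-9β-yl tiglate
Conditions: Ac2O, pyridine, DMAP (cat.), CH2Cl2, 0 °C
Reagents that add atoms: acetic anhydride, CC(=O)OC(C)=O
Why: Selective acetylation of the equatorial secondary C8 hydroxyl; the tertiary C11 hydroxyl does not react at 0 °C, and the weakly basic medium gives the tiglate no alkoxide neighbour to migrate to.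

Step 15
Reactants: 24 acetate tertiary alcohol
Product: 25 (4S,5R,7R,8R,9S,10S)-8-acetoxy-2-oxoeremophil-11-en-9-yl (E)-2-methylbut-2-enoate (target)
Conditions: MeO2CN(−)SO2N(+)Et3 (Burgess reagent), toluene, 50 °C
Reagents that add atoms: none
Why: Burgess dehydration of a tertiary alcohol by syn elimination from the sulfamate; the six methyl hydrogens are freely accessible, whereas the C7 hydrogen is axial on the β face between the C9 tiglate and the C5–C4 bond and its loss would create a tetrasubstituted alkene with allylic strain against the C8 acetate, so the isopropenyl isomer should dominate.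

## Compound list

1 | (+)-3-carene, (1S,6R)-3,7,7-trimethylbicyclo[4.1.0]hept-3-ene | CC1=CC[C@@H]2[C@H](C1)C2(C)C | starting material
2 | (1R,6S)-4,7,7-trimethylbicyclo[4.1.0]hept-3-en-2-one (car-3-en-5-one) | CC1=CC(=O)[C@@H]2[C@H](C1)C2(C)C | intermediate
3 | (S)-5-(2-hydroxypropan-2-yl)-3-methylcyclohex-2-en-1-one | CC(C)(O)[C@H]1CC(C)=CC(=O)C1 | intermediate
4 | bis(trimethylsilyl) dienol ether of 3 | CC(C)(O[Si](C)(C)C)[C@H]1CC(C)=CC(O[Si](C)(C)C)=C1 | intermediate
5 | (5S,6R)-3-methyl-6-(trimethylsilyloxy)-5-(2-trimethylsilyloxypropan-2-yl)cyclohex-2-en-1-one | CC(C)(O[Si](C)(C)C)[C@H]1CC(C)=CC(=O)[C@@H]1O[Si](C)(C)C | intermediate (not isolated)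
6 | (5S,6R)-6-hydroxy-5-(2-hydroxypropan-2-yl)-3-methylcyclohex-2-en-1-one | CC(C)(O)[C@H]1CC(C)=CC(=O)[C@@H]1O | intermediate
7 | trans-fused acetonide of 6 (2,2,4,4,6-pentamethyl-4a,5-dihydro-4H-1,3-benzodioxin-8(8aH)-one) | CC2(C)[C@H]1CC(C)=CC(=O)[C@@H]1OC(C)(C)O2 | intermediate
8 | isopropenylmagnesium bromide | CC(=C)[Mg]Br | starting material
9 | trimethylsilyl enol ether of the conjugate adduct (C9=C10, C5 β-isopropenyl, α-methyl) | CC2(C)[C@H]1C[C@@](C(C)=C)(C)C=C(O[Si](C)(C)C)[C@@H]1OC(C)(C)O2 | intermediate
10 | lithium enolate corresponding to 9 | CC2(C)[C@H]1C[C@@](C(C)=C)(C)C=C([O-])[C@@H]1OC(C)(C)O2.[Li+] | intermediate (not isolated)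
11 | Mannich base (C10 dimethylaminomethyl, C9 ketone) | CC2(C)[C@H]1C[C@@](C(C)=C)(C)C(CN(C)C)C(=O)[C@@H]1OC(C)(C)O2 | intermediate (not isolated)
12 | methiodide of 11 | CC2(C)[C@H]1C[C@@](C(C)=C)(C)C(C[N+](C)(C)C)C(=O)[C@@H]1OC(C)(C)O2.[I-] | intermediate (not isolated)
13 | α-methylene ketone (C9 ketone, C10=C1H2) | CC2(C)[C@H]1C[C@@](C(C)=C)(C)C(=C)C(=O)[C@@H]1OC(C)(C)O2 | intermediate
14 | allylic alcohol (C9 β-hydroxyl) | CC2(C)[C@H]1C[C@@](C(C)=C)(C)C(=C)[C@H](O)[C@@H]1OC(C)(C)O2 | intermediate
15 | C9 triethylsilyl ether, ring A 1,4-diene (key-step precursor) | CC2(C)[C@H]1C[C@@](C(C)=C)(C)C(=C)[C@H](O[Si](CC)(CC)CC)[C@@H]1OC(C)(C)O2 | intermediate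
16 | carbon monoxide | [C-]#[O+] | starting material
17 | B-thexyl borinane (boron in the place of C2) | CC2(C)[C@H]1C[C@@]3(C)[C@H](CB(C(C)(C)C(C)C)C[C@@H]3C)[C@H](O[Si](CC)(CC)CC)[C@@H]1OC(C)(C)O2 | intermediate (not isolated)
18 | C2 carbinol bearing hydroxy(thexyl)boryl | CC2(C)[C@H]1C[C@@]3(C)[C@H](CC(O)(B(O)C(C)(C)C(C)C)C[C@@H]3C)[C@H](O[Si](CC)(CC)CC)[C@@H]1OC(C)(C)O2 | intermediate (not isolated)
19 | 8β,11-(isopropylidenedioxy)-9β-(triethylsilyloxy)-cis-eremophilan-2-one (key-step product) | CC2(C)[C@H]1C[C@@]3(C)[C@H](CC(=O)C[C@@H]3C)[C@H](O[Si](CC)(CC)CC)[C@@H]1OC(C)(C)O2 | intermediate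
20 | 9β-hydroxy-8β,11-(isopropylidenedioxy)-cis-eremophilan-2-one | CC2(C)[C@H]1C[C@@]3(C)[C@H](CC(=O)C[C@@H]3C)[C@H](O)[C@@H]1OC(C)(C)O2 | intermediate
21 | tigloyl chloride, (E)-2-methylbut-2-enoyl chloride | C/C=C(\C)C(Cl)=O | starting material
22 | 8β,11-(isopropylidenedioxy)-2-oxo-cis-eremophilan-9β-yl tiglate | CC2(C)[C@H]1C[C@@]3(C)[C@H](CC(=O)C[C@@H]3C)[C@H](OC(=O)/C(C)=C/C)[C@@H]1OC(C)(C)O2 | intermediate
23 | 8β,11-dihydroxy-2-oxo-cis-eremophilan-9β-yl tiglate | CC(C)(O)[C@H]1C[C@@]2(C)[C@H](CC(=O)C[C@@H]2C)[C@H](OC(=O)/C(C)=C/C)[C@@H]1O | intermediate
24 | 8β-acetoxy-11-hydroxy-2-oxo-cis-eremophilan-9β-yl tiglate | CC(C)(O)[C@H]1C[C@@]2(C)[C@H](CC(=O)C[C@@H]2C)[C@H](OC(=O)/C(C)=C/C)[C@@H]1OC(C)=O | intermediate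
25 | (4S,5R,7R,8R,9S,10S)-8-acetoxy-2-oxoeremophil-11-en-9-yl (E)-2-methylbut-2-enoate | C=C(C)[C@H]1C[C@@]2(C)[C@H](CC(=O)C[C@@H]2C)[C@H](OC(=O)/C(C)=C/C)[C@@H]1OC(C)=O | target

## Step count and least certain steps

Total step count: 15. Longest linear sequence: 15 steps (1 to 25); the route is fully linear.

**Step 10 (key step).** Three things are most likely to go wrong:
- The borane may attack the isopropenyl group first, giving open-chain or oligomeric boranes instead of the boracycle.
- Facial selectivity at C10 may be eroded.
- The second boron-to-carbon migration may stall, or the thexyl group may lose 2,3-dimethylbut-2-ene at 50 °C, on a boracycle that is hindered on both sides.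

The fallback keeps the same two bonds but replaces the migration chemistry by a carbonyl dianion equivalent. It sets out from 15. The boracycle 17 is formed as before and oxidised with NaOH/H2O2 to the C1,C3-diol F1, which already holds both new stereocentres. Triphenylphosphine, iodine and imidazole give the diiodide F2. Double alkylation of 2-lithio-1,3-dithiane (n-BuLi in two portions, THF/DMPU; the second alkylation is intramolecular) gives the spiro dithioketal F3. Neutral dethioketalisation (MeI, CaCO3, aqueous MeCN) returns to the route at 19.

**Step 2.** The tertiary cation may lose a proton instead of capturing water. The resulting isopropylidene dienone can tautomerise irreversibly to a phenol, and the hydroxy enone itself can re-ionise on long exposure to acid. The fallback separates ring opening from hydration. It sets out from 2: HBr in acetic acid at 0 °C traps the cation irreversibly as the tertiary bromide (S)-5-(2-bromopropan-2-yl)-3-methylcyclohex-2-en-1-one F4. Silver-assisted solvolysis (AgNO3, aqueous acetone, 2,6-lutidine) returns to the route at 3.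

**Step 8.** Facial selectivity may be insufficient with a small hydride on a flattened, conjugated ketone, and some conjugate reduction is possible. The fallback moves the reduction to a saturated ketone, where a bulky hydride can be used. It sets out from the Mannich base 11 (step 7 stopped before quaternisation; C10 equilibrated to the equatorial epimer). Li(s-Bu)3BH in THF at −78 °C should attack from the α face only and give the amino alcohol F5. Oxidation with H2O2 in methanol gives the amine oxide F6, and thermal syn elimination (Cope elimination, 80–110 °C) forms the exocyclic methylene and returns to the route at 14.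

**Step 12.** Acylation of the axial C9 hydroxyl, 1,3-diaxial to the C5–C4 bond, may be slow. Prolonged heating favours γ-deprotonation of the acid chloride and formation of deconjugated ester. The fallback builds the tiglate double bond after a less demanding acylation. It sets out from 20. The small and more electrophilic 2-bromopropanoyl bromide (pyridine, CH2Cl2) gives the 2-bromopropanoate F7. Arbuzov reaction with P(OEt)3 at 110 °C gives the phosphonate F8. Horner–Wadsworth–Emmons olefination with acetaldehyde (LiCl, DBU, MeCN) forms the (E)-2-methylbut-2-enoate and returns to the route at 22.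

**Step 15.** The C7 proton may be lost instead of a methyl proton, and the C8 acetate carbonyl may participate in the developing C11 cation, leading to acyl transfer. The fallback unveils the alkene before the acetate is present, next to a bulky group that cannot participate. It sets out from 23. Selective silylation of the secondary hydroxyl (Et3SiCl, imidazole) gives the C8 silyl ether F9. Anti elimination through the chlorosulfite (SOCl2, pyridine, −40 °C) gives the isopropenyl compound F10. HF·pyridine frees the C8 alcohol F11, and acetylation (Ac2O, pyridine, DMAP) returns to the route at 25.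

## Further compounds

F1 | step 10 | C1,C3-diol from oxidation of the boracycle | CC2(C)[C@H]1C[C@@]([C@@H](C)CO)(C)[C@H](CO)[C@H](O[Si](CC)(CC)CC)[C@@H]1OC(C)(C)O2
F2 | step 10 | C1,C3-diiodide | CC2(C)[C@H]1C[C@@]([C@@H](C)CI)(C)[C@H](CI)[C@H](O[Si](CC)(CC)CC)[C@@H]1OC(C)(C)O2
F3 | step 10 | C2 spiro-1,3-dithiane of 19 | CC2(C)[C@H]1C[C@@]3(C)[C@H](CC4(SCCCS4)C[C@@H]3C)[C@H](O[Si](CC)(CC)CC)[C@@H]1OC(C)(C)O2
F4 | step 2 | (S)-5-(2-bromopropan-2-yl)-3-methylcyclohex-2-en-1-one | CC(C)(Br)[C@H]1CC(C)=CC(=O)C1
F5 | step 8 | amino alcohol (C9 β-hydroxyl, C10 dimethylaminomethyl) | CC2(C)[C@H]1C[C@@](C(C)=C)(C)C(CN(C)C)[C@H](O)[C@@H]1OC(C)(C)O2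
F6 | step 8 | amine oxide of F5 | CC2(C)[C@H]1C[C@@](C(C)=C)(C)C(C[N+](C)(C)[O-])[C@H](O)[C@@H]1OC(C)(C)O2
F7 | step 12 | C9 2-bromopropanoate of 20 | CC2(C)[C@H]1C[C@@]3(C)[C@H](CC(=O)C[C@@H]3C)[C@H](OC(=O)C(C)Br)[C@@H]1OC(C)(C)O2
F8 | step 12 | C9 2-(diethoxyphosphoryl)propanoate of 20 | CC2(C)[C@H]1C[C@@]3(C)[C@H](CC(=O)C[C@@H]3C)[C@H](OC(=O)C(C)P(=O)(OCC)OCC)[C@@H]1OC(C)(C)O2
F9 | step 15 | C8 triethylsilyl ether of 23 | CC(C)(O)[C@H]1C[C@@]2(C)[C@H](CC(=O)C[C@@H]2C)[C@H](OC(=O)/C(C)=C/C)[C@@H]1O[Si](CC)(CC)CC
F10 | step 15 | isopropenyl compound with C8 triethylsilyl ether | C=C(C)[C@H]1C[C@@]2(C)[C@H](CC(=O)C[C@@H]2C)[C@H](OC(=O)/C(C)=C/C)[C@@H]1O[Si](CC)(CC)CC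
F11 | step 15 | 8β-hydroxy-2-oxoeremophil-11-en-9β-yl tiglate | C=C(C)[C@H]1C[C@@]2(C)[C@H](CC(=O)C[C@@H]2C)[C@H](OC(=O)/C(C)=C/C)[C@@H]1O
A1 | alternative 1 | cis-decal-6-en-2-one with C1 dimethyl ketal and C8 benzyl ether | C1=C[C@@]2(C)[C@H](C(OC)(OC)C(=O)C[C@@H]2C)C[C@H]1OCc1ccccc1
A2 | alternative 1 | bicyclo[2.2.2]octenol with (Z)-propenyl carbinol | O[C@]1(/C=C\C)C(OC)(OC)[C@@H]2C[C@@H](OCc3ccccc3)[C@H]1C=C2C
A3 | alternative 2 | cis-fused 6-oxo decalin silyl enol ether acetonide | C=C(C)[C@H]1C(=O)[C@@]2(C)[C@H](C=C(O[Si](C)(C)C(C)(C)C)C[C@@H]2C)[C@@H]3OC(C)(C)O[C@H]13
A4 | alternative 2 | acyclic silyloxydiene tiglyl ketone | C=C(O[Si](C)(C)C(C)(C)C)/C=C/[C@@H]1OC(C)(C)O[C@@H]1[C@@H](C(C)=C)C(=O)/C(C)=C/C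
A5 | alternative 3 | cis-decalin with C7 acetyl, C8 hydroxyl, C9 p-methoxybenzyl ether (trans to O8) and C2 ketal | CC(=O)[C@H]1C[C@@]2(C)[C@H](CC3(OCCO3)C[C@@H]2C)[C@@H](OCc2ccc(OC)cc2)[C@@H]1O
A6 | alternative 3 | methylenecyclohexane aldehyde | C=C1[C@@H](C)CC2(OCCO2)C[C@@H]1[C@@H](OCc1ccc(OC)cc1)C=O
A7 | alternative 3 | but-3-en-2-one | CC(=O)C=C
A8 | alternative 3 | C9 epimer of A5 that matches the target | CC(=O)[C@H]1C[C@@]2(C)[C@H](CC3(OCCO3)C[C@@H]2C)[C@H](OCc2ccc(OC)cc2)[C@@H]1O
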